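**Retrosynthetic overview**
- The acetate goes on last, onto the C6 hydroxymethyl group, which travels through the route as a silyl ether. Ring A (2,6-dimethoxyphenyl) is bought with its ketone carbon attached.
- Feature: ring B (C1 aroyl, C2 OH, C3 H, C4 Me, C5 OMe, C6 CH2OAc) is a 3-aroyl-4-pyranone in disguise. The pyranone carbonyl carbon is C2, the aroyl-bearing carbon is C1, the two carbons on the ring oxygen are C6 and C4, and only the methoxy carbon C5 is absent.
- Key disconnection: C5–C6 and C4–C5, a (5+1) exchange of the ring oxygen for the carbon of (methoxymethylene)triphenylphosphorane by conjugate addition, ring opening and Wittig closure.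
- The pyranone ring is made first (step 3) and turned into ring B (step 4). It is cut into acetylketene and an enaminone whose nitrogen marks the future ring-oxygen carbon; the enaminone goes back to dimethylamine and an ynone, and the ynone to 2,6-dimethoxybenzoyl chloride and a silyl propargyl ether.

Key step: step 4

Remark on the chemistry: ring B is numbered C1 (aroyl) to C6 (CH2OAc) throughout. The target has no stereocentre; the geometry of enaminone 4 and the two stereocentres of transient 7 are lost in step 3.

Step 1
Reactants: 1 2,6-dimethoxybenzoyl chloride; 2 tert-butyldimethyl(prop-2-yn-1-yloxy)silane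
Product: 3 4-[(tert-butyldimethylsilyl)oxy]-1-(2,6-dimethoxyphenyl)but-2-yn-1-one
Conditions: PdCl2(PPh3)2 (2 mol%), CuI (4 mol%), Et3N (1.5 equiv), THF, rt
Reagents that add atoms: none
Why: Acyl Sonogashira coupling: oxidative addition of the acid chloride, alkynyl transfer from copper and reductive elimination should give the ynone under anhydrous amine conditions that leave the silyl ether alone.

Step 2
Reactants: 3 4-[(tert-butyldimethylsilyl)oxy]-1-(2,6-dimethoxyphenyl)but-2-yn-1-one
Product: 4 (E)-4-[(tert-butyldimethylsilyl)oxy]-3-(dimethylamino)-1-(2,6-dimethoxyphenyl)but-2-en-1-one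
Conditions: Me2NH (2.0 M in THF, 1.5 equiv), THF, 0 °C to rt
Reagents that add atoms: dimethylamine, CNC
Why: Aza-Michael addition of a secondary amine to an ynone places nitrogen on the β-carbon only, which fixes the carbon that will later carry the ring oxygen (future C6); the expected E geometry is of no consequence.

Step 3
Reactants: 4 (E)-4-[(tert-butyldimethylsilyl)oxy]-3-(dimethylamino)-1-(2,6-dimethoxyphenyl)but-2-en-1-one; 5 2,2,6-trimethyl-4H-1,3-dioxin-4-one
Product: 8 2-{[(tert-butyldimethylsilyl)oxy]methyl}-3-(2,6-dimethoxybenzoyl)-6-methyl-4H-pyran-4-one, via acetylketene 6 (not isolated), via aminodihydropyranone 7 (not isolated)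
Conditions: 5 (2.5 equiv, slow addition), PhMe, 110 °C, N2 sweep
Reagents that add atoms: none
Why: Retro-[4+2] of the dioxinone releases acetylketene, which should undergo the known [4+2] annulation of acylketenes with enamines (C-acylation at the nucleophilic α-carbon, closure of the acetyl oxygen on the iminium carbon), and β-elimination of dimethylamine then gives the 4-pyranone with its ring oxygen on the silyloxymethyl carbon.

Step 4
Reactants: 8 2-{[(tert-butyldimethylsilyl)oxy]methyl}-3-(2,6-dimethoxybenzoyl)-6-methyl-4H-pyran-4-one; 9 (methoxymethyl)triphenylphosphonium chloride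
Product: 12 [2-{[(tert-butyldimethylsilyl)oxy]methyl}-6-hydroxy-3-methoxy-4-methylphenyl](2,6-dimethoxyphenyl)methanone, via (methoxymethylene)triphenylphosphorane 10 (not isolated), via phosphonium enolate 11 (not isolated)
Conditions: 9 (3.0 equiv), KN(SiMe3)2 (2.8 equiv), THF, 0 °C; then 8, −78 °C to rt, then 50 °C; aq. NH4Cl
Reagents that add atoms: none
Why: Proposed new method: ylide 10 should add in conjugate fashion to the silyloxymethyl-bearing ring carbon of 8 (future C6, activated by both the ring carbonyl and the 3-aroyl group), the doubly stabilised enolate should expel the ring oxygen to give the open zwitterion 11, and a second equivalent of 10 should deprotonate its P–CH(OMe) carbon so that a phosphorane is regenerated within the chain. Ring B then closes by intramolecular Wittig olefination, the ylide carbon (C5) attacking the methyl ketone carbonyl (C4) in a 6-exo-trig addition, and loss of Ph3PO from the oxaphosphetane gives the C4=C5 bond and with it the aromatic C2 phenoxide, protonated on work-up. The closest known reactions are the conversion of pyrylium salts into benzenes by alkylidenephosphoranes or nitromethane and carbanion-induced ring transformations of pyranones into arenes; a neutral 4-pyranone has not been carried through this sequence by a phosphorus ylide. No stereocentre is created. The step needs attack at an oxygen-bearing ring carbon and not at a carbonyl, which the substrate secures because the ring carbonyl is a vinylogous ester of low electrophilicity and the diaryl ketone is shielded by the two ortho methoxy groups, while in 11 the methyl ketone is the only carbonyl the ylide carbon can reach through a six-membered ring. Should 10 add at the methyl-bearing carbon instead, the isomeric open chain would close on the silyloxymethyl ketone to the same phenoxide, with the shielded aryl ketone as the only competitor.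

Step 5
Reactants: 12 [2-{[(tert-butyldimethylsilyl)oxy]methyl}-6-hydroxy-3-methoxy-4-methylphenyl](2,6-dimethoxyphenyl)methanone
Product: 13 (2,6-dimethoxyphenyl)[6-hydroxy-2-(hydroxymethyl)-3-methoxy-4-methylphenyl]methanone
Conditions: HF·pyridine, pyridine, THF, 0 °C to rt
Reagents that add atoms: none
Why: Fluoride-driven Si–O cleavage of the primary silyl ether; the pyridine buffer should keep the medium too weakly acidic to ionise the new benzylic alcohol or ketalise the chelated diaryl ketone, and the aryl methyl ethers are inert.

Step 6
Reactants: 13 (2,6-dimethoxyphenyl)[6-hydroxy-2-(hydroxymethyl)-3-methoxy-4-methylphenyl]methanone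
Product: 14 preacredinone A, [2-(2,6-dimethoxybenzoyl)-3-hydroxy-6-methoxy-5-methylphenyl]methyl acetate
Conditions: Ac2O (1.1 equiv), pyridine, CH2Cl2, 0 °C
Reagents that add atoms: acetic anhydride, CC(=O)OC(C)=O
Why: Nucleophilic acyl substitution should take the primary benzylic alcohol much faster than the phenol, whose hydroxyl is locked in a hydrogen bond to the ortho ketone and is not deprotonated by pyridine, so one equivalent of anhydride without an acyl-transfer catalyst acetylates the alcohol selectively.

**Compound list**
1 | 2,6-dimethoxybenzoyl chloride | COc1cccc(OC)c1C(=O)Cl | starting material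
2 | tert-butyldimethyl(prop-2-yn-1-yloxy)silane | C#CCO[Si](C)(C)C(C)(C)C | starting material
3 | 4-[(tert-butyldimethylsilyl)oxy]-1-(2,6-dimethoxyphenyl)but-2-yn-1-one | COc1cccc(OC)c1C(=O)C#CCO[Si](C)(C)C(C)(C)C | intermediate
4 | (E)-4-[(tert-butyldimethylsilyl)oxy]-3-(dimethylamino)-1-(2,6-dimethoxyphenyl)but-2-en-1-one | COc1cccc(OC)c1C(=O)/C=C(/N(C)C)CO[Si](C)(C)C(C)(C)C | intermediate
5 | 2,2,6-trimethyl-4H-1,3-dioxin-4-one | CC1=CC(=O)OC(C)(C)O1 | starting material
6 | acetylketene (3-oxobut-1-en-1-one) | CC(=O)C=C=O | intermediate
7 | 2-{[(tert-butyldimethylsilyl)oxy]methyl}-2-(dimethylamino)-3-(2,6-dimethoxybenzoyl)-6-methyl-2,3-dihydro-4H-pyran-4-one (racemic, diastereomers not defined) | COc1cccc(OC)c1C(=O)C1C(=O)C=C(C)OC1(CO[Si](C)(C)C(C)(C)C)N(C)C | intermediate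
8 | 2-{[(tert-butyldimethylsilyl)oxy]methyl}-3-(2,6-dimethoxybenzoyl)-6-methyl-4H-pyran-4-one | COc1cccc(OC)c1C(=O)c1c(CO[Si](C)(C)C(C)(C)C)oc(C)cc1=O | intermediate
9 | (methoxymethyl)triphenylphosphonium chloride | COC[P+](c1ccccc1)(c1ccccc1)c1ccccc1.[Cl-] | starting material
10 | (methoxymethylene)triphenylphosphorane | COC=P(c1ccccc1)(c1ccccc1)c1ccccc1 | intermediate
11 | [2-{[(tert-butyldimethylsilyl)oxy]methyl}-3-(2,6-dimethoxybenzoyl)-1-methoxy-6-oxido-4-oxohepta-2,5-dien-1-yl]triphenylphosphonium, zwitterion (racemic, alkene geometry not fixed) | COC(C(CO[Si](C)(C)C(C)(C)C)=C(C(=O)c1c(OC)cccc1OC)C(=O)C=C(C)[O-])[P+](c1ccccc1)(c1ccccc1)c1ccccc1 | intermediate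
12 | [2-{[(tert-butyldimethylsilyl)oxy]methyl}-6-hydroxy-3-methoxy-4-methylphenyl](2,6-dimethoxyphenyl)methanone | COc1cccc(OC)c1C(=O)c1c(O)cc(C)c(OC)c1CO[Si](C)(C)C(C)(C)C | intermediate
13 | (2,6-dimethoxyphenyl)[6-hydroxy-2-(hydroxymethyl)-3-methoxy-4-methylphenyl]methanone | COc1cccc(OC)c1C(=O)c1c(O)cc(C)c(OC)c1CO | intermediate
14 | preacredinone A, [2-(2,6-dimethoxybenzoyl)-3-hydroxy-6-methoxy-5-methylphenyl]methyl acetate | COc1cccc(OC)c1C(=O)c1c(O)cc(C)c(OC)c1COC(C)=O | target

Total step count: 6. Longest linear sequence: 6 steps (from 1 and 2 to 14).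

**Steps most likely to fail**

Risk 1 (step 4, the proposed new method).
- What may go wrong: the basic ylide may only shuttle protons to and from the methyl and OCH2 groups of 8, or the open-chain phosphorane may fail to close on the enolate-masked ketone, so that no benzene ring forms.
- Fallback, from ynone 3 back to 12: ring B would be made by a Diels–Alder benzannulation instead. Commercial 4-methylfuran-2(5H)-one is silylated (Me3SiOTf, Et3N, CH2Cl2, 0 °C) to 4-methyl-2-[(trimethylsilyl)oxy]furan F1. Cycloaddition of F1 with 3 (PhMe, 80 °C, under argon) should join the unsubstituted α-carbon of the furan, its nucleophilic terminus, to the β-carbon of the ynone and give the 7-oxanorbornadiene cycloadduct F2, which is not isolated. Dilute aqueous acid on work-up opens the oxygen bridge and removes the trimethylsilyl group to give hydroquinone F3, in which the bridging oxygen has become the C5 hydroxyl and the silyloxy carbon the C2 hydroxyl. Methylation (MeI, 1.1 equiv, K2CO3, acetone, rt) at the C5 hydroxyl, the only one not chelated to the ketone, should give 12.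

Risk 2 (step 3).
- What may go wrong: acylation of the push–pull enaminone may be slower than dimerisation of acetylketene, or the dimethylamine released may add back to the electrophilic pyranone and open it.
- Fallback, from 4 back to 8: the amine is removed before the annulation. Mild hydrolysis of 4 (aq. oxalic acid, THF, 0 °C) gives 4-[(tert-butyldimethylsilyl)oxy]-1-(2,6-dimethoxyphenyl)butane-1,3-dione F4. Its enol is annulated with acetylketene from 5 (PhMe, 110 °C, then a trace of pyridinium p-toluenesulfonate) by C-acylation at the central carbon and cyclodehydration, the acylketene/β-dicarbonyl route to 3-acyl-4-pyranones. This should give 8 with loss of water only; the ring oxygen is expected on the silyloxymethyl side because the 2,6-dimethoxyphenyl ketone is shielded.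

Risk 3 (step 6).
- What may go wrong: loss of chemoselectivity, the phenol being acetylated along with the alcohol.
- Fallback, from 13 back to 14: both hydroxyls are acetylated on purpose (Ac2O, pyridine, DMAP, CH2Cl2, rt) to [3-acetoxy-2-(2,6-dimethoxybenzoyl)-6-methoxy-5-methylphenyl]methyl acetate F5. The aryl acetate, an activated ester ortho to the ketone, is then removed selectively by aminolysis (pyrrolidine, 1.1 equiv, CH2Cl2, 0 °C), which should leave the alkyl acetate and give 14.

Further compounds
F1 | step 4 | 4-methyl-2-[(trimethylsilyl)oxy]furan | Cc1coc(O[Si](C)(C)C)c1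
F2 | step 4 | {3-{[(tert-butyldimethylsilyl)oxy]methyl}-5-methyl-1-[(trimethylsilyl)oxy]-7-oxabicyclo[2.2.1]hepta-2,5-dien-2-yl}(2,6-dimethoxyphenyl)methanone (racemic, not isolated) | C[Si](C)(C)OC12OC(C(C)=C1)C(CO[Si](C)(C)C(C)(C)C)=C2C(=O)c1c(OC)cccc1OC
F3 | step 4 | [2-{[(tert-butyldimethylsilyl)oxy]methyl}-3,6-dihydroxy-4-methylphenyl](2,6-dimethoxyphenyl)methanone | COc1cccc(OC)c1C(=O)c1c(O)cc(C)c(O)c1CO[Si](C)(C)C(C)(C)C
F4 | step 3 | 4-[(tert-butyldimethylsilyl)oxy]-1-(2,6-dimethoxyphenyl)butane-1,3-dione | COc1cccc(OC)c1C(=O)CC(=O)CO[Si](C)(C)C(C)(C)C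
F5 | step 6 | [3-acetoxy-2-(2,6-dimethoxybenzoyl)-6-methoxy-5-methylphenyl]methyl acetate | COc1cccc(OC)c1C(=O)c1c(OC(C)=O)cc(C)c(OC)c1COC(C)=O
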